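**Strategy.** Numbering the 1,2-dioxane O1–O2–C3–C4–C5–C6, the route rests on breaking O2–C3. C3 carries the CH2CO2H arm, so the ring is a β-peroxy acid, which is read as a β-lactone opened at its alkyl C–O bond. In one operation, ozonolysis in methanol turns a remote 1,1-disubstituted alkene into the C6 methoxy hydroperoxy ketal, whose terminal oxygen then displaces the lactone carboxylate at C3 with inversion. The ring closes, the free acid appears and C3 is set; C6 follows from anomeric equilibration. The precursor is an (R)-4-alkyloxetan-2-one with a 3-methylidene chain, made by catalytic asymmetric ketene–aldehyde cycloaddition; the enyne is added last by Sonogashira coupling.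

Key step: step 4

Assumption: O-trimethylsilylquinidine with LiClO4 is taken to give the (R)-4-alkyl β-lactone (quinine-derived catalysts giving the (S) series); if the sense proves opposite, O-trimethylsilylquinine is used and nothing else changes.

**Step 1**
Reactants: 1 (5-chloropent-1-yn-1-yl)trimethylsilane; 2 prop-2-yn-1-ol
Product: 4 2-methylidene-7-(trimethylsilyl)hept-6-yn-1-ol, via Grignard reagent 3 (not isolated)
Conditions: 1, Mg, THF, reflux; then 2 (0.4 equiv), CuI (10 mol %), Et2O/THF, −10 °C to rt; aq. NH4Cl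
Reagents that add atoms: none
Why: CuI-catalysed carbomagnesiation of the propargylic alkoxide places the alkyl group on the internal alkyne carbon (chelated alkenylmagnesium alkoxide), a standard entry to 2-substituted allylic alcohols; no stereocentre is formed.

**Step 2**
Reactants: 4 2-methylidene-7-(trimethylsilyl)hept-6-yn-1-ol
Product: 6 4-methylidene-9-(trimethylsilyl)non-8-ynal, via allyl vinyl ether 5 (not isolated)
Conditions: butyl vinyl ether (solvent), Pd(OAc)2 (5 mol %), 1,10-phenanthroline (5 mol %), rt; filter, concentrate; then PhMe, 150 °C, sealed tube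
Reagents that add atoms: butyl vinyl ether (C=COCCCC)
Why: Palladium-diacetate-catalysed transfer vinylation followed by aliphatic Claisen [3,3]-rearrangement converts the allylic alcohol into the γ,δ-unsaturated aldehyde with the double bond moved into the methylidene position; no stereocentre is formed.

**Step 3**
Reactants: 6 4-methylidene-9-(trimethylsilyl)non-8-ynal
Product: 7 (4R)-4-[3-methylidene-8-(trimethylsilyl)oct-7-yn-1-yl]oxetan-2-one
Conditions: AcCl, iPr2NEt, O-trimethylsilylquinidine (10 mol %), LiClO4 (50 mol %), CH2Cl2/Et2O, −78 °C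
Reagents that add atoms: acetyl chloride (CC(Cl)=O)
Why: Cinchona-alkaloid/LiClO4-catalysed acyl halide–aldehyde cyclocondensation (formal [2+2] of in situ ketene with an enolizable aldehyde), in which the alkaloid-bound acetyl enolate adds to one face of the lithium-activated aldehyde, so the catalyst sets the lactone carbon as (R).

**Step 4**
Reactants: 7 (4R)-4-[3-methylidene-8-(trimethylsilyl)oct-7-yn-1-yl]oxetan-2-one
Product: 10 2-[(3S,6R)-6-methoxy-6-[5-(trimethylsilyl)pent-4-yn-1-yl]-1,2-dioxan-3-yl]acetic acid, via hydroperoxy ketal 8 (not isolated), via C6-epimer mixture 9 (not isolated)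
Conditions: O3, CH2Cl2/MeOH (5:1), Sudan Red 7B, −78 °C; N2 purge, concentrate at 0 °C; Sc(OTf)3 (10 mol %), CH2Cl2/Et2O (0.02 M), 0 °C to rt; then MeOH (10 equiv), rt
Reagents that add atoms: ozone ([O-][O+]=O); methanol (CO)
Why: Proposed new method: ozone cleaves only the 1,1-disubstituted alkene (silyl alkyne and lactone are inert at −78 °C), methanol traps the ketone oxide as hydroperoxy ketal 8, and once methanol is removed Sc(OTf)3 activates the lactone carbonyl so that the terminal peroxide oxygen displaces the carboxylate from the β-carbon by SN2 alkyl–oxygen cleavage, closing the 1,2-dioxane and releasing the acetic acid arm. The closest known reaction types are the Lewis-acid-promoted intramolecular opening of oxetanes by hydroperoxy ketals to 1,2-dioxanes and the invertive alkyl–oxygen opening of β-lactones by tethered oxygen nucleophiles to tetrahydrofurans; the hydroperoxide–β-lactone pairing itself is not an established reaction. Ring closure is 6-exo-tet, whereas acyl attack would need an eight-membered perester and attack by the methoxy or inner peroxide oxygen leads only to a reversible five-membered oxonium ion. C3 is set as (S) by inversion of the (R)-lactone carbon. C6 is not controlled kinetically (9 is an epimer mixture) but thermodynamically: acid and methanol ionize the ring ketal to a cyclic peroxycarbenium ion, and methanol returns to favour the epimer with axial methoxy (anomeric effect) and both carbon substituents equatorial, which is (6R). The step needs chemoselective ozonolysis, alkyl- over acyl-oxygen cleavage, and SN2 displacement over ionization; the dye end point, the ring-size bias and the unstabilized secondary centre are expected to secure these.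

**Step 5**
Reactants: 11 undec-1-yne
Product: 13 (E)-1-iodoundec-1-ene, via alkenylzirconocene chloride 12 (not isolated)
Conditions: Cp2Zr(H)Cl, THF, rt; then I2, 0 °C
Reagents that add atoms: iodine (II)
Why: Hydrozirconation is a syn, anti-Markovnikov addition and iodinolysis of the C–Zr bond proceeds with retention, so only the (E)-iodide should form.

**Step 6**
Reactants: 10 2-[(3S,6R)-6-methoxy-6-[5-(trimethylsilyl)pent-4-yn-1-yl]-1,2-dioxan-3-yl]acetic acid; 13 (E)-1-iodoundec-1-ene
Product: 15 2-[(3S,6R)-6-[(E)-hexadec-6-en-4-yn-1-yl]-6-methoxy-1,2-dioxan-3-yl]acetic acid, via terminal alkyne acid 14 (not isolated)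
Conditions: K2CO3 (3 equiv), MeOH/THF, rt; then degas, 13, PdCl2(PPh3)2 (3 mol %), CuI (6 mol %), rt, dark; aq. citric acid to pH 4
Reagents that add atoms: none
Why: Carbonate-mediated methanolysis of the alkynyl C–Si bond followed by Sonogashira coupling, which retains the (E) geometry of the iodide; the acid is present as its carboxylate, which disfavours base-induced β-elimination of the peroxide, and no stereocentre is touched.

**Compound list**
1 | (5-chloropent-1-yn-1-yl)trimethylsilane | C[Si](C)(C)C#CCCCCl | starting material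
2 | prop-2-yn-1-ol | C#CCO | starting material
3 | [5-(trimethylsilyl)pent-4-yn-1-yl]magnesium chloride | C[Si](C)(C)C#CCCC[Mg]Cl | intermediate
4 | 2-methylidene-7-(trimethylsilyl)hept-6-yn-1-ol | C[Si](C)(C)C#CCCCC(=C)CO | intermediate
5 | {6-[(ethenyloxy)methyl]hept-6-en-1-yn-1-yl}trimethylsilane | C[Si](C)(C)C#CCCCC(=C)COC=C | intermediate
6 | 4-methylidene-9-(trimethylsilyl)non-8-ynal | C[Si](C)(C)C#CCCCC(=C)CCC=O | intermediate
7 | (4R)-4-[3-methylidene-8-(trimethylsilyl)oct-7-yn-1-yl]oxetan-2-one | C[Si](C)(C)C#CCCCC(=C)CC[C@@H]1CC(=O)O1 | intermediate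
8 | (4R)-4-[3-hydroperoxy-3-methoxy-8-(trimethylsilyl)oct-7-yn-1-yl]oxetan-2-one (both ketal epimers) | C[Si](C)(C)C#CCCCC(OC)(OO)CC[C@@H]1CC(=O)O1 | intermediate
9 | 2-[(3S)-6-methoxy-6-[5-(trimethylsilyl)pent-4-yn-1-yl]-1,2-dioxan-3-yl]acetic acid (C6 epimer mixture) | C[Si](C)(C)C#CCCCC1(OC)CC[C@@H](CC(=O)O)OO1 | intermediate
10 | 2-[(3S,6R)-6-methoxy-6-[5-(trimethylsilyl)pent-4-yn-1-yl]-1,2-dioxan-3-yl]acetic acid | C[Si](C)(C)C#CCCC[C@]1(OC)CC[C@@H](CC(=O)O)OO1 | intermediate
11 | undec-1-yne | CCCCCCCCCC#C | starting material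
12 | chlorobis(cyclopentadienyl)[(E)-undec-1-en-1-yl]zirconium (rings drawn σ-bonded) | CCCCCCCCC/C=C/[Zr](Cl)(C1C=CC=C1)C1C=CC=C1 | intermediate
13 | (E)-1-iodoundec-1-ene | CCCCCCCCC/C=C/I | intermediate
14 | 2-[(3S,6R)-6-methoxy-6-(pent-4-yn-1-yl)-1,2-dioxan-3-yl]acetic acid | C#CCCC[C@]1(OC)CC[C@@H](CC(=O)O)OO1 | intermediate
15 | 2-[(3S,6R)-6-[(E)-hexadec-6-en-4-yn-1-yl]-6-methoxy-1,2-dioxan-3-yl]acetic acid | CCCCCCCCC/C=C/C#CCCC[C@]1(OC)CC[C@@H](CC(=O)O)OO1 | target

**Step count.** Total: 6 steps. Longest linear sequence: 5 steps (1, 2, 3, 4, 6); step 5 is a one-step side branch.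

**Steps most likely to fail**

1. Step 4 (proposed new method). The acid may ionize or fragment the acyclic hydroperoxy ketal before the lactone is attacked. Intermolecular acyl attack may give oligomeric peresters. The C6 equilibration may stop short of a useful preference.
Fallback (known chemistry), setting out from 7 and returning at 10: LiBH4 in THF reduces the lactone to 1,3-diol F1. TsCl/pyridine at 0 °C sulfonylates the primary hydroxyl to give primary tosylate F2, and NaH in THF closes it (4-exo-tet, stereocentre untouched) to (R)-oxetane F3. Ozonolysis in CH2Cl2/MeOH gives hydroperoxy ketal F4. Under Yb(OTf)3 or TMSOTf catalysis this undergoes the established 6-exo opening of an oxetane by a hydroperoxy ketal, with inversion, to C6-epimer mixture F5. Acid/MeOH equilibration as in step 4 gives dioxane ethanol F6, and TEMPO/PhI(OAc)2 in MeCN/pH 7 buffer oxidizes the primary alcohol to acid 10.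

2. Step 3. Self-aldol or ketene dimerization may outrun the cycloaddition with this enolizable aldehyde, and facial selectivity may be insufficient.
Fallback, setting out from 4 and returning at 7, with the stereocentre taken from the chiral pool: Appel bromination (CBr4, PPh3) gives allylic bromide F7. Its allylic Grignard reagent F8 (Mg, THF, −15 °C) opens (R)-epichlorohydrin (ClC[C@H]1CO1) at the unsubstituted ring carbon under CuI catalysis to chlorohydrin F9. NaOH closes (R)-epoxide F10. Ring-expanding carbonylation with [(salph)Al(THF)2][Co(CO)4] under CO (60 bar, THF, 50 °C) inserts CO into the CH2–O bond with retention at the stereocentre and gives 7.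

3. Step 6. Phosphine or zerovalent palladium may reduce the O–O bond, and oxidative alkyne homocoupling may consume 14.
Fallback, setting out from 6 and returning at 15, so that no metal-catalysed step follows peroxide formation: K2CO3/MeOH gives alkynal F11. Sonogashira coupling with 13 (PdCl2(PPh3)2, CuI, Et3N) gives enynal F12. The ketene cycloaddition of step 3 gives enyne lactone F13. Ozonolysis then relies on the faster reaction of the isolated 1,1-disubstituted alkene than of the conjugated enyne (dye end point) and gives hydroperoxy ketal F14. This cyclizes as in step 4 to C6-epimer mixture F15 and equilibrates to 15.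

**Further compounds**
F1 | step 4 | (3R)-6-methylidene-11-(trimethylsilyl)undec-10-yne-1,3-diol | C[Si](C)(C)C#CCCCC(=C)CC[C@@H](O)CCO
F2 | step 4 | (3R)-3-hydroxy-6-methylidene-11-(trimethylsilyl)undec-10-yn-1-yl 4-methylbenzenesulfonate | C[Si](C)(C)C#CCCCC(=C)CC[C@@H](O)CCOS(=O)(=O)c1ccc(C)cc1
F3 | step 4 | (2R)-2-[3-methylidene-8-(trimethylsilyl)oct-7-yn-1-yl]oxetane | C[Si](C)(C)C#CCCCC(=C)CC[C@@H]1CCO1
F4 | step 4 | (2R)-2-[3-hydroperoxy-3-methoxy-8-(trimethylsilyl)oct-7-yn-1-yl]oxetane (both ketal epimers) | C[Si](C)(C)C#CCCCC(OC)(OO)CC[C@@H]1CCO1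
F5 | step 4 | 2-[(3S)-6-methoxy-6-[5-(trimethylsilyl)pent-4-yn-1-yl]-1,2-dioxan-3-yl]ethan-1-ol (C6 epimer mixture) | C[Si](C)(C)C#CCCCC1(OC)CC[C@@H](CCO)OO1
F6 | step 4 | 2-[(3S,6R)-6-methoxy-6-[5-(trimethylsilyl)pent-4-yn-1-yl]-1,2-dioxan-3-yl]ethan-1-ol | C[Si](C)(C)C#CCCC[C@]1(OC)CC[C@@H](CCO)OO1
F7 | step 3 | [6-(bromomethyl)hept-6-en-1-yn-1-yl]trimethylsilane | C[Si](C)(C)C#CCCCC(=C)CBr
F8 | step 3 | [2-methylidene-7-(trimethylsilyl)hept-6-yn-1-yl]magnesium bromide | C[Si](C)(C)C#CCCCC(=C)C[Mg]Br
F9 | step 3 | (2R)-1-chloro-5-methylidene-10-(trimethylsilyl)dec-9-yn-2-ol | C[Si](C)(C)C#CCCCC(=C)CC[C@@H](O)CCl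
F10 | step 3 | (2R)-2-[3-methylidene-8-(trimethylsilyl)oct-7-yn-1-yl]oxirane | C[Si](C)(C)C#CCCCC(=C)CC[C@@H]1CO1
F11 | step 6 | 4-methylidenenon-8-ynal | C#CCCCC(=C)CCC=O
F12 | step 6 | (E)-4-methylideneicos-10-en-8-ynal | CCCCCCCCC/C=C/C#CCCCC(=C)CCC=O
F13 | step 6 | (4R)-4-[(E)-3-methylidenenonadec-9-en-7-yn-1-yl]oxetan-2-one | CCCCCCCCC/C=C/C#CCCCC(=C)CC[C@@H]1CC(=O)O1
F14 | step 6 | (4R)-4-[(E)-3-hydroperoxy-3-methoxynonadec-9-en-7-yn-1-yl]oxetan-2-one (both ketal epimers) | CCCCCCCCC/C=C/C#CCCCC(OC)(OO)CC[C@@H]1CC(=O)O1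
F15 | step 6 | 2-[(3S)-6-[(E)-hexadec-6-en-4-yn-1-yl]-6-methoxy-1,2-dioxan-3-yl]acetic acid (C6 epimer mixture) | CCCCCCCCC/C=C/C#CCCCC1(OC)CC[C@@H](CC(=O)O)OO1
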